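**Retrosynthetic overview**
1. Target ⇒ removal of five O-benzyl groups and C–B → C–OH on flavanone ring B ⇒ a protected (2S)-flavanone–flavone biaryl whose ring B carries a pinacol boronate in place of the para oxygen.
2. Key disconnection: the flavanone pyranone (ring C) is opened at O1–C2 and at C4–C4a, leaving a biaryl phenol and an (R)-4-aryl-β-lactone. The lactone C4 becomes C2 with inversion and its carbonyl becomes C4, in a one-pot phenoxide SN2 opening / Friedel–Crafts acylation (formal [3+3]).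
3. Enabling feature: flavanone ring A is a phloroglucinol ring in which O1 is flanked by C8 (blocked by the 8,8''-biaryl bond) and by C4a, the only free ortho carbon, activated by O1, O5 and O7. Ring B's para-OH, which would make C2 a quinone-methide (SN1) position, is masked as boron so that C2 can be set by clean inversion.
4. Biaryl phenol ⇐ Suzuki–Miyaura coupling of 8-iodo-tri-O-benzylapigenin (from apigenin) with an arylboronate made by directed lithiation of MOM-protected 3,5-bis(benzyloxy)phenol; lactone ⇐ asymmetric ketene–aldehyde [2+2].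
5. Ring order: the three rings of the apigenin half (purchased) → biaryl axis → flavanone ring C (key step, which also brings ring B and C2) → unmasking of the phenols.

Key step: step 8

Remark: the SMILES defines C2 only and gives no descriptor for the 8,8''-biaryl axis (four ortho oxygen substituents), so the axis is left uncontrolled and compounds from 8 on are carried as mixtures of the two axial isomers.

**Route**

Step 1
Reactants: 1 apigenin
Product: 2 5,7-bis(benzyloxy)-2-[4-(benzyloxy)phenyl]-4H-chromen-4-one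
Conditions: BnBr (4.5 equiv), K2CO3, DMF, 90 °C
Reagents that add atoms: benzyl bromide, BrCc1ccccc1
Why: Williamson etherification of all three phenols should go to completion with excess halide and heat, the chelated 5-OH being the slowest to react.

Step 2
Reactants: 2 5,7-bis(benzyloxy)-2-[4-(benzyloxy)phenyl]-4H-chromen-4-one
Product: 3 5,7-bis(benzyloxy)-2-[4-(benzyloxy)phenyl]-8-iodo-4H-chromen-4-one
Conditions: NIS (1.1 equiv), CF3CO2H (cat.), CH2Cl2/MeCN, 0 °C → rt
Reagents that add atoms: N-iodosuccinimide, O=C1CCC(=O)N1I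
Why: Electrophilic aromatic iodination should occur on the trioxygenated ring A at C8, the position 5,7-di-O-alkylflavones offer to electrophiles in preference to C6, which lies between two benzyloxy groups.

Step 3
Reactants: 4 3,5-bis(benzyloxy)phenol
Product: 5 1,3-bis(benzyloxy)-5-(methoxymethoxy)benzene
Conditions: NaH, MOMCl, DMF, 0 °C → rt
Reagents that add atoms: chloromethyl methyl ether, COCCl
Why: Williamson-type O-alkylation of the sodium phenoxide installs an acetal that directs the next lithiation and is later cleaved by dilute acid without loss of benzyl ethers.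

Step 4
Reactants: 5 1,3-bis(benzyloxy)-5-(methoxymethoxy)benzene
Product: 7 2-[2,4-bis(benzyloxy)-6-(methoxymethoxy)phenyl]-4,4,5,5-tetramethyl-1,3,2-dioxaborolane, via aryllithium 6 (not isolated)
Conditions: n-BuLi, THF, 0 °C; then i-PrOBpin, −78 °C → rt
Reagents that add atoms: 2-isopropoxy-4,4,5,5-tetramethyl-1,3,2-dioxaborolane, CC(C)OB1OC(C)(C)C(C)(C)O1
Why: Directed ortho-metalation should take place at one of the two equivalent positions flanked by the chelating OMOM group and a benzyloxy group rather than between the two benzyloxy groups, and the aryllithium is trapped by the borate.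

Step 5
Reactants: 3 5,7-bis(benzyloxy)-2-[4-(benzyloxy)phenyl]-8-iodo-4H-chromen-4-one; 7 2-[2,4-bis(benzyloxy)-6-(methoxymethoxy)phenyl]-4,4,5,5-tetramethyl-1,3,2-dioxaborolane
Product: 8 5,7-bis(benzyloxy)-8-[2,4-bis(benzyloxy)-6-(methoxymethoxy)phenyl]-2-[4-(benzyloxy)phenyl]-4H-chromen-4-one
Conditions: Pd(OAc)2 (5 mol%), SPhos (10 mol%), K3PO4, toluene/H2O, 100 °C
Reagents that add atoms: none
Why: Suzuki–Miyaura coupling with a bulky dialkylbiarylphosphine, the ligand class used for tetra-ortho-substituted biaryls, should join C8 of the flavone to the boron-bearing carbon, the aryl iodide being the only site for oxidative addition.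

Step 6
Reactants: 8 5,7-bis(benzyloxy)-8-[2,4-bis(benzyloxy)-6-(methoxymethoxy)phenyl]-2-[4-(benzyloxy)phenyl]-4H-chromen-4-one
Product: 9 5,7-bis(benzyloxy)-8-[2,4-bis(benzyloxy)-6-hydroxyphenyl]-2-[4-(benzyloxy)phenyl]-4H-chromen-4-one
Conditions: HCl (cat.), MeOH/THF, 50 °C
Reagents that add atoms: none
Why: Acid-catalysed acetal exchange with methanol removes only the MOM group, since aryl benzyl ethers and the flavone are stable to dilute HCl.

Step 7
Reactants: 10 4-(4,4,5,5-tetramethyl-1,3,2-dioxaborolan-2-yl)benzaldehyde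
Product: 11 (4R)-4-[4-(4,4,5,5-tetramethyl-1,3,2-dioxaborolan-2-yl)phenyl]oxetan-2-one
Conditions: AcCl, i-Pr2NEt, O-trimethylsilylquinine (10 mol%), LiClO4 (50 mol%), CH2Cl2/Et2O, −78 °C
Reagents that add atoms: acetyl chloride, CC(Cl)=O
Why: Catalytic asymmetric ketene–aldehyde [2+2] cycloaddition, in which ketene made in situ is bound by the cinchona alkaloid as an acylammonium enolate and adds to one face of the lithium-activated aldehyde, so the alkaloid sets C4; the quinine-derived catalyst is expected to give (R), and its quinidine-derived pseudoenantiomer is taken if a model run shows the opposite sense.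

Step 8
Reactants: 9 5,7-bis(benzyloxy)-8-[2,4-bis(benzyloxy)-6-hydroxyphenyl]-2-[4-(benzyloxy)phenyl]-4H-chromen-4-one; 11 (4R)-4-[4-(4,4,5,5-tetramethyl-1,3,2-dioxaborolan-2-yl)phenyl]oxetan-2-one
Product: 14 (2S)-5,7-bis(benzyloxy)-8-{5,7-bis(benzyloxy)-2-[4-(benzyloxy)phenyl]-4-oxo-4H-chromen-8-yl}-2-[4-(4,4,5,5-tetramethyl-1,3,2-dioxaborolan-2-yl)phenyl]-2,3-dihydro-4H-chromen-4-one, via sodium 3-aryloxypropanoate 12 (not isolated), via mixed trifluoroacetic anhydride 13 (not isolated)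
Conditions: NaH (1.05 equiv), 15-crown-5, THF, 0 °C, then 11 (1.3 equiv), 0 °C → rt; then CH2Cl2, (CF3CO)2O (4 equiv), 0 °C → rt (one pot)
Reagents that add atoms: none
Why: Proposed new method: the sodium phenoxide of 9 should open the strained lactone 11 by SN2 attack at the benzylic carbon (alkyl–oxygen cleavage) to give carboxylate 12, which trifluoroacetic anhydride turns into mixed anhydride 13 that acylates the neighbouring ring carbon; the closest known reactions are the opening of β-propiolactone by phenoxides to 3-aryloxypropanoic acids, the invertive SN2 opening of 4-substituted β-lactones by azide, thiolate and cuprate nucleophiles, and the TFAA-mediated Friedel–Crafts cyclisation of 3-aryloxypropanoic acids to chroman-4-ones. Ring C is closed at carbon, by 6-exo-trig electrophilic substitution at C4a, after the O1–C2 bond has been made intermolecularly. The C2 stereocentre is set stereospecifically, since backside attack inverts the (R) centre of 11 to (S) and no later stage touches it. Alkyl- over acyl-oxygen cleavage is expected because acyl attack is reversible (the β-alkoxide of the resulting aryl ester re-closes the lactone and expels the phenoxide) whereas the SN2 opening is not, and elimination from the four-membered ring is stereoelectronically disfavoured. Clean inversion and survival of the benzylic aryl ether in the acidic second stage rest on ring B carrying boron rather than oxygen at its para position, so that no quinone-methide-like benzylic cation can form. The acylation site is fixed by the substrate, because of the two positions ortho to O1 the carbon that becomes C8 is the biaryl carbon and only C4a, activated by three oxygens, is free.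

Step 9
Reactants: 14 (2S)-5,7-bis(benzyloxy)-8-{5,7-bis(benzyloxy)-2-[4-(benzyloxy)phenyl]-4-oxo-4H-chromen-8-yl}-2-[4-(4,4,5,5-tetramethyl-1,3,2-dioxaborolan-2-yl)phenyl]-2,3-dihydro-4H-chromen-4-one
Product: 15 (2S)-5,7-bis(benzyloxy)-8-{5,7-bis(benzyloxy)-2-[4-(benzyloxy)phenyl]-4-oxo-4H-chromen-8-yl}-2-(4-hydroxyphenyl)-2,3-dihydro-4H-chromen-4-one
Conditions: Oxone (KHSO5, 1.1 equiv), acetone/THF/H2O, 0 °C, 15 min
Reagents that add atoms: potassium peroxymonosulfate, [K+].[O-]S(=O)(=O)OO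
Why: ipso-Hydroxylation of the arylboronate (peroxide adds to boron, the aryl group migrates from boron to oxygen, the borate is hydrolysed) should be complete in minutes under slightly acidic conditions that leave the ketones, the benzyl ethers and C2 untouched.

Step 10
Reactants: 15 (2S)-5,7-bis(benzyloxy)-8-{5,7-bis(benzyloxy)-2-[4-(benzyloxy)phenyl]-4-oxo-4H-chromen-8-yl}-2-(4-hydroxyphenyl)-2,3-dihydro-4H-chromen-4-one
Product: 16 (2S)-5,7-dihydroxy-8-[5,7-dihydroxy-2-(4-hydroxyphenyl)-4-oxo-4H-chromen-8-yl]-2-(4-hydroxyphenyl)-2,3-dihydro-4H-chromen-4-one (target)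
Conditions: H2 (1 atm), 10% Pd/C, THF/MeOH, rt
Reagents that add atoms: none
Why: Catalytic hydrogenolysis frees the five benzylated phenols under neutral conditions, so the (2S) centre, which epimerises by ring opening in base, is kept; the reaction is stopped at full debenzylation to spare the flavone double bond and the benzylic C2–O1 bond.

**Compound list**

1 | apigenin, 5,7-dihydroxy-2-(4-hydroxyphenyl)-4H-chromen-4-one | O=c1cc(-c2ccc(O)cc2)oc2cc(O)cc(O)c12 | starting material
2 | 5,7-bis(benzyloxy)-2-[4-(benzyloxy)phenyl]-4H-chromen-4-one | O=c1cc(-c2ccc(OCc3ccccc3)cc2)oc2cc(OCc3ccccc3)cc(OCc3ccccc3)c12 | intermediate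
3 | 5,7-bis(benzyloxy)-2-[4-(benzyloxy)phenyl]-8-iodo-4H-chromen-4-one | O=c1cc(-c2ccc(OCc3ccccc3)cc2)oc2c(I)c(OCc3ccccc3)cc(OCc3ccccc3)c12 | intermediate
4 | 3,5-bis(benzyloxy)phenol | Oc1cc(OCc2ccccc2)cc(OCc2ccccc2)c1 | starting material
5 | 1,3-bis(benzyloxy)-5-(methoxymethoxy)benzene | COCOc1cc(OCc2ccccc2)cc(OCc2ccccc2)c1 | intermediate
6 | [2,4-bis(benzyloxy)-6-(methoxymethoxy)phenyl]lithium | [Li]c1c(OCOC)cc(OCc2ccccc2)cc1OCc1ccccc1 | intermediate
7 | 2-[2,4-bis(benzyloxy)-6-(methoxymethoxy)phenyl]-4,4,5,5-tetramethyl-1,3,2-dioxaborolane | CC1(C)OB(OC1(C)C)c1c(OCOC)cc(OCc2ccccc2)cc1OCc1ccccc1 | intermediate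
8 | 5,7-bis(benzyloxy)-8-[2,4-bis(benzyloxy)-6-(methoxymethoxy)phenyl]-2-[4-(benzyloxy)phenyl]-4H-chromen-4-one | O=c1cc(-c2ccc(OCc3ccccc3)cc2)oc2c(-c3c(OCOC)cc(OCc4ccccc4)cc3OCc3ccccc3)c(OCc3ccccc3)cc(OCc3ccccc3)c12 | intermediate
9 | 5,7-bis(benzyloxy)-8-[2,4-bis(benzyloxy)-6-hydroxyphenyl]-2-[4-(benzyloxy)phenyl]-4H-chromen-4-one | O=c1cc(-c2ccc(OCc3ccccc3)cc2)oc2c(-c3c(O)cc(OCc4ccccc4)cc3OCc3ccccc3)c(OCc3ccccc3)cc(OCc3ccccc3)c12 | intermediate
10 | 4-(4,4,5,5-tetramethyl-1,3,2-dioxaborolan-2-yl)benzaldehyde | O=Cc1ccc(B2OC(C)(C)C(C)(C)O2)cc1 | starting material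
11 | (4R)-4-[4-(4,4,5,5-tetramethyl-1,3,2-dioxaborolan-2-yl)phenyl]oxetan-2-one | O=C1C[C@H](c2ccc(B3OC(C)(C)C(C)(C)O3)cc2)O1 | intermediate
12 | sodium (3S)-3-(3,5-bis(benzyloxy)-2-{5,7-bis(benzyloxy)-2-[4-(benzyloxy)phenyl]-4-oxo-4H-chromen-8-yl}phenoxy)-3-[4-(4,4,5,5-tetramethyl-1,3,2-dioxaborolan-2-yl)phenyl]propanoate | [Na+].[O-]C(=O)C[C@@H](c1ccc(B2OC(C)(C)C(C)(C)O2)cc1)Oc1cc(OCc2ccccc2)cc(OCc2ccccc2)c1-c1c(OCc2ccccc2)cc(OCc2ccccc2)c2c(=O)cc(-c3ccc(OCc4ccccc4)cc3)oc12 | intermediate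
13 | mixed anhydride of the (3S)-acid of 12 with trifluoroacetic acid | FC(F)(F)C(=O)OC(=O)C[C@@H](c1ccc(B2OC(C)(C)C(C)(C)O2)cc1)Oc1cc(OCc2ccccc2)cc(OCc2ccccc2)c1-c1c(OCc2ccccc2)cc(OCc2ccccc2)c2c(=O)cc(-c3ccc(OCc4ccccc4)cc3)oc12 | intermediate
14 | (2S)-5,7-bis(benzyloxy)-8-{5,7-bis(benzyloxy)-2-[4-(benzyloxy)phenyl]-4-oxo-4H-chromen-8-yl}-2-[4-(4,4,5,5-tetramethyl-1,3,2-dioxaborolan-2-yl)phenyl]-2,3-dihydro-4H-chromen-4-one | O=C1C[C@@H](c2ccc(B3OC(C)(C)C(C)(C)O3)cc2)Oc2c1c(OCc1ccccc1)cc(OCc1ccccc1)c2-c1c(OCc2ccccc2)cc(OCc2ccccc2)c2c(=O)cc(-c3ccc(OCc4ccccc4)cc3)oc12 | intermediate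
15 | (2S)-5,7-bis(benzyloxy)-8-{5,7-bis(benzyloxy)-2-[4-(benzyloxy)phenyl]-4-oxo-4H-chromen-8-yl}-2-(4-hydroxyphenyl)-2,3-dihydro-4H-chromen-4-one | O=C1C[C@@H](c2ccc(O)cc2)Oc2c1c(OCc1ccccc1)cc(OCc1ccccc1)c2-c1c(OCc2ccccc2)cc(OCc2ccccc2)c2c(=O)cc(-c3ccc(OCc4ccccc4)cc3)oc12 | intermediate
16 | (2S)-5,7-dihydroxy-8-[5,7-dihydroxy-2-(4-hydroxyphenyl)-4-oxo-4H-chromen-8-yl]-2-(4-hydroxyphenyl)-2,3-dihydro-4H-chromen-4-one | O=C1C[C@@H](c2ccc(O)cc2)Oc2c1c(O)cc(O)c2-c1c(O)cc(O)c2c(=O)cc(-c3ccc(O)cc3)oc12 | target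

**Step count and risks**

Total steps: 10. Longest linear sequence: 7 steps (steps 1, 2, 5, 6, 8, 9, 10 from apigenin; equally steps 3, 4, 5, 6, 8, 9, 10 from 3,5-bis(benzyloxy)phenol).

Steps most likely to fail:

1. Step 8 (Proposed new method). The phenoxide may attack the lactone carbonyl (acyl–oxygen cleavage, followed by retro-aldol or elimination of the aryl ester) faster than it displaces at the hindered benzylic carbon, or the displacement may lose stereochemical fidelity through partial ionisation. The fallback uses known chemistry, sets out from 9 and comes back at 16; it sets C2 by carbon–carbon instead of carbon–oxygen bond formation and carries the ring B oxygen from the start. The sodium phenoxide of 9 is alkylated with β-propiolactone (NaH, THF), the established alkyl–oxygen opening at an unsubstituted CH2, to give 3-(3,5-bis(benzyloxy)-2-{5,7-bis(benzyloxy)-2-[4-(benzyloxy)phenyl]-4-oxo-4H-chromen-8-yl}phenoxy)propanoic acid F1. TFAA in CH2Cl2 cyclises it to 5,7-bis(benzyloxy)-8-{5,7-bis(benzyloxy)-2-[4-(benzyloxy)phenyl]-4-oxo-4H-chromen-8-yl}-2,3-dihydro-4H-chromen-4-one F2. Aerobic dehydrogenation (Pd(OCOCF3)2, DMSO, O2, AcOH, 80 °C) gives 5,7-bis(benzyloxy)-8-{5,7-bis(benzyloxy)-2-[4-(benzyloxy)phenyl]-4-oxo-4H-chromen-8-yl}-4H-chromen-4-one F3. Enantioselective conjugate addition of 4-(benzyloxy)phenylboronic acid (Pd(OCOCF3)2, t-BuPyOx in the enantiomeric form that gives (2S), expected to be (R), NH4PF6, H2O, ClCH2CH2Cl, 60 °C) should react only at the 2-unsubstituted chromone, the 2-aryl chromone of the apigenin half being a β,β-disubstituted enone. This gives (2S)-5,7-bis(benzyloxy)-8-{5,7-bis(benzyloxy)-2-[4-(benzyloxy)phenyl]-4-oxo-4H-chromen-8-yl}-2-[4-(benzyloxy)phenyl]-2,3-dihydro-4H-chromen-4-one F4, and hydrogenolysis under the conditions of step 10 gives 16.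

2. Step 7. Ketene dimerisation and slow addition to an aromatic aldehyde may outcompete the cycloaddition, or the face selectivity may be poor. The fallback sets out from 10 and comes back at 11, making the stereocentre by ketone reduction instead of cycloaddition. Roskamp homologation of 10 with ethyl diazoacetate (SnCl2 cat., CH2Cl2) gives ethyl 3-oxo-3-[4-(4,4,5,5-tetramethyl-1,3,2-dioxaborolan-2-yl)phenyl]propanoate F5. Asymmetric transfer hydrogenation (RuCl(p-cymene)[(R,R)-TsDPEN], HCO2H/Et3N) gives ethyl (3R)-3-hydroxy-3-[4-(4,4,5,5-tetramethyl-1,3,2-dioxaborolan-2-yl)phenyl]propanoate F6. LiOH in THF/H2O at 0 °C gives (3R)-3-hydroxy-3-[4-(4,4,5,5-tetramethyl-1,3,2-dioxaborolan-2-yl)phenyl]propanoic acid F7. Lactonisation by carboxyl activation (PhSO2Cl, pyridine, 0 °C), which leaves the carbinol configuration unchanged, gives 11.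

3. Step 5. Protodeboronation of the 2,6-dialkoxyarylboronate in hot aqueous base may outrun transmetalation onto the hindered arylpalladium iodide. The fallback sets out from 5 and comes back at 8, replacing the boronate by an organozinc reagent coupled without base or water. Compound 5 is lithiated as in step 4 to aryllithium 6 and transmetalated with ZnCl2 (THF, −78 °C → rt) to [2,4-bis(benzyloxy)-6-(methoxymethoxy)phenyl]zinc chloride F8. Negishi coupling of F8 with 3 (Pd2(dba)3, SPhos, THF, 65 °C) gives 8.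

**Further compounds**

F1 | step 8 | 3-(3,5-bis(benzyloxy)-2-{5,7-bis(benzyloxy)-2-[4-(benzyloxy)phenyl]-4-oxo-4H-chromen-8-yl}phenoxy)propanoic acid | OC(=O)CCOc1cc(OCc2ccccc2)cc(OCc2ccccc2)c1-c1c(OCc2ccccc2)cc(OCc2ccccc2)c2c(=O)cc(-c3ccc(OCc4ccccc4)cc3)oc12
F2 | step 8 | 5,7-bis(benzyloxy)-8-{5,7-bis(benzyloxy)-2-[4-(benzyloxy)phenyl]-4-oxo-4H-chromen-8-yl}-2,3-dihydro-4H-chromen-4-one | O=C1CCOc2c1c(OCc1ccccc1)cc(OCc1ccccc1)c2-c1c(OCc2ccccc2)cc(OCc2ccccc2)c2c(=O)cc(-c3ccc(OCc4ccccc4)cc3)oc12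
F3 | step 8 | 5,7-bis(benzyloxy)-8-{5,7-bis(benzyloxy)-2-[4-(benzyloxy)phenyl]-4-oxo-4H-chromen-8-yl}-4H-chromen-4-one | O=c1ccoc2c1c(OCc1ccccc1)cc(OCc1ccccc1)c2-c1c(OCc2ccccc2)cc(OCc2ccccc2)c2c(=O)cc(-c3ccc(OCc4ccccc4)cc3)oc12
F4 | step 8 | (2S)-5,7-bis(benzyloxy)-8-{5,7-bis(benzyloxy)-2-[4-(benzyloxy)phenyl]-4-oxo-4H-chromen-8-yl}-2-[4-(benzyloxy)phenyl]-2,3-dihydro-4H-chromen-4-one | O=C1C[C@@H](c2ccc(OCc3ccccc3)cc2)Oc2c1c(OCc1ccccc1)cc(OCc1ccccc1)c2-c1c(OCc2ccccc2)cc(OCc2ccccc2)c2c(=O)cc(-c3ccc(OCc4ccccc4)cc3)oc12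
F5 | step 7 | ethyl 3-oxo-3-[4-(4,4,5,5-tetramethyl-1,3,2-dioxaborolan-2-yl)phenyl]propanoate | CCOC(=O)CC(=O)c1ccc(B2OC(C)(C)C(C)(C)O2)cc1
F6 | step 7 | ethyl (3R)-3-hydroxy-3-[4-(4,4,5,5-tetramethyl-1,3,2-dioxaborolan-2-yl)phenyl]propanoate | CCOC(=O)C[C@@H](O)c1ccc(B2OC(C)(C)C(C)(C)O2)cc1
F7 | step 7 | (3R)-3-hydroxy-3-[4-(4,4,5,5-tetramethyl-1,3,2-dioxaborolan-2-yl)phenyl]propanoic acid | OC(=O)C[C@@H](O)c1ccc(B2OC(C)(C)C(C)(C)O2)cc1
F8 | step 5 | [2,4-bis(benzyloxy)-6-(methoxymethoxy)phenyl]zinc chloride | Cl[Zn]c1c(OCOC)cc(OCc2ccccc2)cc1OCc1ccccc1
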